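The cyclohexene ring (numbering: C1 quaternary carbinol, C2 CHOAc, C3 and C6 CHOBz, C4=C5, C7 CH2OBz) is opened at the allylic bond between carbinol carbon C3 and alkene carbon C4. The plan exploits the (Z)-configured O–C3–C4=C5–C6–O unit of that ring. The precursor is a bicyclic furanose lactol in which the C6 oxygen masks the C3 aldehyde and C6 carries a (Z)-2-iodovinyl group (C5=C4–I). In one operation, iodine–lithium exchange, lactolate opening and 6-exo addition of C4 to C3 exchange the furanose for the carbocycle, set C3 and free three hydroxyl groups for benzoylation, without extra protecting groups. D-Mannose delivers C6, C1, C2, C3 and the C1/C2 configuration, formaldehyde C7, an acetylide C4/C5.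

Key step: step 8

Remark on the chemistry: s5 and s6 denote the two mannose carbons (sugar C5 and C6) that are excised in step 7. Lactols 3 and 12 (and lactolate 13) are anomeric mixtures and 5 is a mixture of C6 epimers, so these centres are left undefined in the SMILES.

Step 1
Reactants: 1 2,3:5,6-di-O-isopropylidene-α-D-mannofuranose; 2 formaldehyde (37 % aqueous)
Product: 3 2-C-(hydroxymethyl)-2,3:5,6-di-O-isopropylidene-D-mannofuranose
Conditions: aq. HCHO, K2CO3, MeOH, 65 °C
Reagents that add atoms: none
Why: Crossed aldol hydroxymethylation of the enolisable lactol: formaldehyde should enter sugar C2 (= C1) anti to the side chain on the dioxolane, giving the only adduct able to re-close to a cis-fused lactol, which sets C1 with C7 trans to C3.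

Step 2
Reactants: 3 2-C-(hydroxymethyl) lactol; 4 trimethylsilylacetylene
Product: 5 open-chain TMS-alkynyl triol (C6 epimers)
Conditions: 4, EtMgBr, THF, 0 °C; then 3, 0 °C to rt; aq. NH4Cl
Reagents that add atoms: none
Why: Grignard addition to the ring-opened lactol builds the C6–C5 bond; the C6 configuration does not matter here, although Felkin–Anh addition is expected to favour the unwanted epimer, because step 3 erases it.

Step 3
Reactants: 5 open-chain TMS-alkynyl triol
Product: 6 TMS-ynone (C6 ketone, drawn in the open keto form)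
Conditions: MnO2 (activated, excess), CH2Cl2, rt
Reagents that add atoms: none
Why: Chemoselective MnO2 oxidation touches only the activated propargylic alcohol, so the primary C7 and the secondary C3 hydroxyl groups need no protection.

Step 4
Reactants: 6 TMS-ynone
Product: 7 (6S)-TMS-alkynyl triol
Conditions: Ru[(R,R)-TsDPEN](p-cymene) (5 mol %), i-PrOH, rt
Reagents that add atoms: none
Why: Noyori asymmetric transfer hydrogenation of an alkynyl ketone: the (R,R)-catalyst tells the alkynyl flank from the quaternary alkyl flank and should give (6S), the same face that the Felkin–Anh model (hydride anti to O–C1) favours, so catalyst and substrate are matched.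

Step 5
Reactants: 7 (6S)-TMS-alkynyl triol
Product: 8 (6S)-iodoalkyne triol
Conditions: NIS, AgNO3 (10 mol %), DMF, rt, dark
Reagents that add atoms: N-iodosuccinimide O=C1CCC(=O)N1I
Why: Silver-catalysed iododesilylation of the alkynylsilane gives the 1-iodoalkyne directly and leaves alcohols and acetonides untouched.

Step 6
Reactants: 8 (6S)-iodoalkyne triol
Product: 9 (Z)-vinyl iodide triol
Conditions: 2-nitrobenzenesulfonyl hydrazide, Et3N, THF/i-PrOH, rt
Reagents that add atoms: none
Why: Diimide reduction adds H2 syn to the iodoalkyne and should therefore give only the (Z)-vinyl iodide without breaking the C–I bond.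

Step 7
Reactants: 9 (Z)-vinyl iodide triol
Product: 12 bicyclic furanose lactol (O bridges C6 and C3; C1/C2 acetonide; Z-iodovinyl on C6; CH2OH on C1), via pentaol 10 (not isolated), via hydroxy aldehyde 11 (not isolated)
Conditions: H5IO6 (3 equiv), EtOAc, 0 °C to rt
Reagents that add atoms: none
Why: Periodic acid hydrolyses the more accessible terminal acetonide and cleaves the freed C3/s5/s6 triol twice (Malaprade glycol cleavage); the C3 aldehyde is then trapped by the cis-disposed C6 hydroxyl as a cis-fused lactol, whereas C7–OH, trans to C3 on the dioxolane, cannot close.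

Step 8
Reactants: 12 bicyclic furanose lactol
Product: 15 (3aS,4R,7S,7aR)-7a-(hydroxymethyl)-2,2-dimethyl-3a,4,7,7a-tetrahydro-1,3-benzodioxole-4,7-diol, via lithium lactolate 13 (not isolated), via lithiated aldehyde 14 (not isolated)
Conditions: t-BuLi (4.2 equiv), THF/Et2O, −78 °C to 0 °C; aq. NH4Cl
Reagents that add atoms: none
Why: t-BuLi first removes both hydroxyl protons, so the aldehyde stays masked as lactolate while iodine–lithium exchange, faster than carbonyl addition and proceeding with retention of the Z geometry, turns C4 into a vinyllithium (13); on warming the lactolate opens to 14 and C4 adds to the C3 aldehyde. The closest known reaction types are the halogen–lithium-exchange-initiated intramolecular 1,2-addition (Parham-type cyclisation) and the addition of organolithium reagents to furanose lactols. The cyclohexene closes in the 6-exo-trig mode, which is possible only because the Z-alkene holds C4 within reach of C3, and the furanose ring is given up in the same operation, which frees O–C6. The new stereocentre C3 is controlled by the cis-fused dioxolane on C1/C2: lithium bridges the aldehyde oxygen and the dioxolane oxygen on C2 (Cram chelate), and closure through the half-chair with the forming alkoxide pseudo-equatorial should place O–C3 trans to O–C2 and cis to O–C6. The step needs the exchange to outrun attack of t-BuLi on the carbonyl group and loss of HI; the lactolate mask, the low temperature and the extra equivalent of t-BuLi that destroys t-BuI secure this.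

Step 9
Reactants: 15 cyclohexene triol acetonide
Product: 16 3,6,7-tri-O-benzoate of 15
Conditions: BzCl, pyridine, DMAP, CH2Cl2, 0 °C to rt
Reagents that add atoms: benzoyl chloride O=C(Cl)c1ccccc1
Why: DMAP-catalysed acylation esterifies the three free hydroxyl groups (C3, C6, C7) in one operation while the C1/C2 diol stays masked.

Step 10
Reactants: 16 tribenzoate acetonide
Product: 17 C1,C2-diol tribenzoate (the target without its acetyl group)
Conditions: TFA/H2O 9:1, CH2Cl2, 0 °C
Reagents that add atoms: none
Why: Acid-catalysed acetal hydrolysis frees the cis C1/C2 diol; the benzoates survive and the acidic medium suppresses acyl migration.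

Step 11
Reactants: 17 C1,C2-diol tribenzoate
Product: 18 target, (1R,2S,3R,6S)-2-acetoxy-3,6-bis(benzoyloxy)-1-[(benzoyloxy)methyl]cyclohex-4-en-1-ol
Conditions: Ac2O, pyridine, DMAP (cat.), CH2Cl2, 0 °C
Reagents that add atoms: acetic anhydride CC(=O)OC(C)=O
Why: Sterically controlled acetylation takes the secondary C2 hydroxyl and leaves the hindered tertiary C1 hydroxyl free.

Compound list
1 | 2,3:5,6-di-O-isopropylidene-α-D-mannofuranose | O[C@H]1O[C@H]([C@H]2COC(C)(C)O2)[C@@H]2OC(C)(C)O[C@H]12 | starting material
2 | formaldehyde | C=O | starting material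
3 | 2-C-(hydroxymethyl)-2,3:5,6-di-O-isopropylidene-D-mannofuranose (lactol carbon = C6, quaternary carbon = C1, CH2OH = C7) | OC1O[C@H]([C@H]2COC(C)(C)O2)[C@@H]2OC(C)(C)O[C@]12CO | intermediate
4 | trimethylsilylacetylene | C#C[Si](C)(C)C | starting material
5 | open-chain triol Me3Si–C4≡C5–C6H(OH)–C1; C1 (also bearing C7H2OH) and C2 form a 2,2-dimethyl-1,3-dioxolane; C2 carries C3H(OH)–[(4R)-2,2-dimethyl-1,3-dioxolan-4-yl]; C6 epimers | C[Si](C)(C)C#CC(O)[C@@]1(CO)OC(C)(C)O[C@H]1[C@H](O)[C@H]1COC(C)(C)O1 | intermediate
6 | C6 ketone of 5 (TMS-ynone, open keto form) | C[Si](C)(C)C#CC(=O)[C@@]1(CO)OC(C)(C)O[C@H]1[C@H](O)[C@H]1COC(C)(C)O1 | intermediate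
7 | (6S)-epimer of 5 | C[Si](C)(C)C#C[C@H](O)[C@@]1(CO)OC(C)(C)O[C@H]1[C@H](O)[C@H]1COC(C)(C)O1 | intermediate
8 | 1-iodoalkyne analogue of 7 | IC#C[C@H](O)[C@@]1(CO)OC(C)(C)O[C@H]1[C@H](O)[C@H]1COC(C)(C)O1 | intermediate
9 | (Z)-vinyl iodide analogue of 7 (I–C4H=C5H–C6) | I/C=C\[C@H](O)[C@@]1(CO)OC(C)(C)O[C@H]1[C@H](O)[C@H]1COC(C)(C)O1 | intermediate
10 | pentaol (9 without the terminal acetonide) | I/C=C\[C@H](O)[C@@]1(CO)OC(C)(C)O[C@H]1[C@H](O)[C@H](O)CO | intermediate
11 | open-chain γ-hydroxy aldehyde (C3 = CHO) | I/C=C\[C@H](O)[C@@]1(CO)OC(C)(C)O[C@H]1C=O | intermediate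
12 | bicyclic furanose lactol: ring O–C3(OH)–C2–C1–C6, C1/C2 acetonide, (Z)-2-iodovinyl on C6, CH2OH on C1 | I/C=C\[C@@H]1OC(O)[C@@H]2OC(C)(C)O[C@]12CO | intermediate
13 | lithium lactolate of 12 with C4–Li and C7–OLi | [Li]/C=C\[C@@H]1OC(O[Li])[C@@H]2OC(C)(C)O[C@]12CO[Li] | intermediate
14 | ring-opened lithiated aldehyde (C4–Li, C6–OLi, C7–OLi, C3 = CHO) | [Li]/C=C\[C@H](O[Li])[C@@]1(CO[Li])OC(C)(C)O[C@H]1C=O | intermediate
15 | (3aS,4R,7S,7aR)-7a-(hydroxymethyl)-2,2-dimethyl-3a,4,7,7a-tetrahydro-1,3-benzodioxole-4,7-diol | O[C@@H]1C=C[C@H](O)[C@@]2(CO)OC(C)(C)O[C@@H]12 | intermediate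
16 | tri-O-benzoate of 15 (C3, C6, C7) | O=C(O[C@@H]1C=C[C@H](OC(=O)c2ccccc2)[C@@]2(COC(=O)c3ccccc3)OC(C)(C)O[C@@H]12)c1ccccc1 | intermediate
17 | (1S,2S,3R,6S)-3,6-bis(benzoyloxy)-1-[(benzoyloxy)methyl]cyclohex-4-ene-1,2-diol | O=C(O[C@@H]1C=C[C@H](OC(=O)c2ccccc2)[C@](O)(COC(=O)c2ccccc2)[C@H]1O)c1ccccc1 | intermediate
18 | target CNP0148821.1 | CC(=O)O[C@H]1[C@H](OC(=O)c2ccccc2)C=C[C@H](OC(=O)c2ccccc2)[C@]1(O)COC(=O)c1ccccc1 | target

Total step count: 11. Longest linear sequence: 11 steps (1 to 18).

Steps most likely to fail

Step 8. t-BuLi may attack the small share of open-chain aldehyde. The vinyllithium may be protonated before the lactolate opens. Closure may also run through the half-chair with a pseudo-axial alkoxide, which would give poor facial selectivity at C3. The fallback closes the same bond by a Nozaki–Hiyama–Kishi reaction on a protected free aldehyde and sets out from 9. Treatment with t-Bu2Si(OTf)2 and 2,6-lutidine ties O–C6 and O–C7 into the six-membered cyclic silylene F1. H5IO6 in EtOAc then gives the silylene aldehyde F2, which cannot form a lactol. CrCl2 with catalytic NiCl2 in DMF closes the ring to the tricyclic allylic alcohol F3; here zerovalent nickel inserts into the C–I bond and the vinyl group passes to trivalent chromium. HF·pyridine removes the silylene, and the route is rejoined at 15.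

Step 4. The ketone may rest as its cyclic hemiketal and turn over slowly. Facial selectivity may erode, or formaldehyde may be lost by retro-aldol cleavage. The fallback replaces catalyst control by substrate control through a temporary ring and sets out from 6. Et2BOMe ties the C7 oxygen and the C6 carbonyl oxygen into the diethylboron chelate F4. NaBH4 at −78 °C (Narasaka–Prasad-type reduction) then delivers hydride to the chelate face anti to C2, which is the same face as in the main route. Methanol work-up returns to 7.

Step 6. Diimide may over-reduce the vinyl iodide to the saturated iodide or stop short of full conversion, which would leave mixtures that are hard to separate. The fallback makes the Z-iodide by radical anti-hydrometalation and sets out from 7. K2CO3 in MeOH gives the terminal alkyne triol F5. HInCl2 (from InCl3 and Et3SiH) with catalytic Et3B and air adds to it to give the (Z)-alkenylindium dichloride F6. Iodolysis with I2 proceeds with retention and rejoins the route at 9.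

Further compounds
F1 | step 8 | C6,C7-O-(di-tert-butylsilylene) derivative of 9 | I/C=C\[C@@H]1O[Si](C(C)(C)C)(C(C)(C)C)OC[C@@]12OC(C)(C)O[C@H]2[C@H](O)[C@H]1COC(C)(C)O1
F2 | step 8 | silylene-protected C3 aldehyde | I/C=C\[C@@H]1O[Si](C(C)(C)C)(C(C)(C)C)OC[C@@]12OC(C)(C)O[C@H]2C=O
F3 | step 8 | tricyclic allylic alcohol (C6,C7-O-silylene derivative of 15) | O[C@@H]1C=C[C@@H]2O[Si](C(C)(C)C)(C(C)(C)C)OC[C@@]23OC(C)(C)O[C@@H]13
F4 | step 4 | C7-O-diethylboryl derivative (boron chelate) of 6 | CCB(CC)OC[C@]1(C(=O)C#C[Si](C)(C)C)OC(C)(C)O[C@H]1[C@H](O)[C@H]1COC(C)(C)O1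
F5 | step 6 | terminal alkyne triol (7 without SiMe3) | C#C[C@H](O)[C@@]1(CO)OC(C)(C)O[C@H]1[C@H](O)[C@H]1COC(C)(C)O1
F6 | step 6 | (Z)-alkenylindium dichloride | Cl[In](Cl)/C=C\[C@H](O)[C@@]1(CO)OC(C)(C)O[C@H]1[C@H](O)[C@H]1COC(C)(C)O1
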